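The nonaene is cut at its two sp2–sp2 single bonds C10–C11 and C10′–C11′. These bracket a symmetric C11–C11′ pentaene, and everything that distinguishes the halves (the 5,6-epoxy-3-acyloxy cyclohexane ring C1–C6 and the 3′-acyloxy ε ring C1′–C6′) lies outside them. One pot joins three pieces: a C12 pentaene bearing tributyltin at C11 and a pinacol boronate at C11′ couples first, without base, with the epoxy-ring C14 dienyl iodide (Stille), then, once phosphate is added, with the ε-ring C14 dienyl iodide (Suzuki). Both palmitates, the oxirane, all five stereocentres and every E double bond are already present in these three precursors, so the coupled product is the target.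

Key step: step 27

Remark: positions are given in carotenoid numbering (C1–C20, primes for the ε half). The target is read as the all-E (3S,5R,6S,3′R,6′R) isomer, with the oxirane anti to the C3 ester and the C3′ ester trans to the C6′ side chain. The three coupling partners map onto this structure with retention at every centre and double bond, so no structural correction is needed.
Remark: α-ionone is used as the racemate and resolved. Simple deprotonated forms of numbered compounds (enolates, carbanions) are not numbered separately.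

**Epoxy-ring fragment**

Step 1
Reactants: 1 ketoisophorone
Product: 2 (6R)-levodione
Conditions: ene reductase OYE2, NADP+ (cat.), glucose dehydrogenase, D-glucose, phosphate buffer pH 7, 30 °C
Reagents that add atoms: none
Why: Enzymatic conjugate reduction (old yellow enzyme) of the enedione C=C, in which flavin hydride and an active-site proton add trans and the enzyme pocket alone sets the methyl-bearing centre as R.

Step 2
Reactants: 2 (6R)-levodione
Product: 3 (4R,6R)-actinol
Conditions: H2 (5 bar), Raney Ni, MeOH, 25 °C; recrystallisation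
Reagents that add atoms: none
Why: Heterogeneous ketone hydrogenation that touches only the unhindered C4 carbonyl (C1 is flanked by CMe2 and CHMe); hydrogen should arrive on the face away from the axial C2 methyl of the chair holding the C6 methyl equatorial, so the 6R centre sets 4R (hydroxyl trans to the methyl), and crystallisation removes any cis epimer.

Step 3
Reactants: 3 (4R,6R)-actinol
Product: 4 (4R,6R)-4-(tert-butyldimethylsilyloxy)-2,2,6-trimethylcyclohexanone
Conditions: TBSCl, imidazole, DMF, 23 °C
Reagents that add atoms: tert-butyldimethylsilyl chloride CC(C)(C)[Si](C)(C)Cl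
Why: Standard imidazole-promoted silylation of a secondary alcohol, giving an ether that survives enolisation, carbonylation, hydride reduction and olefination.

Step 4
Reactants: 4 (4R,6R)-4-(tert-butyldimethylsilyloxy)-2,2,6-trimethylcyclohexanone
Product: 5 (4R)-4-(tert-butyldimethylsilyloxy)-2,6,6-trimethylcyclohex-1-en-1-yl trifluoromethanesulfonate
Conditions: LiN(iPr)2, THF, −78 °C; then PhNTf2, −78 → 0 °C
Reagents that add atoms: N-phenylbis(trifluoromethanesulfonimide) O=S(=O)(N(c1ccccc1)S(=O)(=O)C(F)(F)F)C(F)(F)F
Why: Enolate O-triflation; only C6 carries an α-hydrogen, so a single tetrasubstituted enol triflate forms, the C6 centre is erased on purpose and the silyloxy centre, which has no leaving group β to the enolate, is untouched.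

Step 5
Reactants: 5 (4R)-4-(tert-butyldimethylsilyloxy)-2,6,6-trimethylcyclohex-1-en-1-yl trifluoromethanesulfonate
Product: 6 methyl (4R)-4-(tert-butyldimethylsilyloxy)-2,6,6-trimethylcyclohex-1-ene-1-carboxylate
Conditions: Pd(OAc)2 (5 mol %), PPh3, CO (1 atm), Et3N, MeOH/DMF, 60 °C
Reagents that add atoms: carbon monoxide [C-]#[O+]; methanol CO
Why: Palladium-catalysed alkoxycarbonylation of an enol triflate (oxidative addition, CO insertion, methanolysis of the acylpalladium), a standard route to hindered cyclohexenecarboxylates.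

Step 6
Reactants: 6 methyl (4R)-4-(tert-butyldimethylsilyloxy)-2,6,6-trimethylcyclohex-1-ene-1-carboxylate
Product: 7 [(4R)-4-(tert-butyldimethylsilyloxy)-2,6,6-trimethylcyclohex-1-en-1-yl]methanol
Conditions: iBu2AlH, CH2Cl2, −78 → 0 °C; aq. potassium sodium tartrate work-up
Reagents that add atoms: none
Why: 1,2-Reduction of the conjugated ester to the primary allylic alcohol by the aluminium hydride, with the silyl ether and the tetrasubstituted alkene inert.

Step 7
Reactants: 7 [(4R)-4-(tert-butyldimethylsilyloxy)-2,6,6-trimethylcyclohex-1-en-1-yl]methanol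
Product: 8 [(1R,4S,6R)-4-(tert-butyldimethylsilyloxy)-2,2,6-trimethyl-7-oxabicyclo[4.1.0]heptan-1-yl]methanol
Conditions: Ti(OiPr)4 (20 mol %), D-(−)-diethyl tartrate (24 mol %), t-BuOOH, 4 Å MS, CH2Cl2, −20 °C
Reagents that add atoms: tert-butyl hydroperoxide CC(C)(C)OO
Why: Sharpless–Katsuki asymmetric epoxidation of a primary allylic alcohol; the titanium tartrate binds the hydroxymethyl group and, with the D-(−) ester, should deliver oxygen to the alkene face anti to the silyloxy group, so both oxirane centres are set by the reagent and helped by the steric bias of the ring substituent.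

Step 8
Reactants: 8 [(1R,4S,6R)-4-(tert-butyldimethylsilyloxy)-2,2,6-trimethyl-7-oxabicyclo[4.1.0]heptan-1-yl]methanol
Product: 9 (1S,4S,6R)-4-(tert-butyldimethylsilyloxy)-2,2,6-trimethyl-7-oxabicyclo[4.1.0]heptane-1-carbaldehyde
Conditions: Pr4N[RuO4] (5 mol %), N-methylmorpholine N-oxide, 4 Å MS, CH2Cl2, 0 → 23 °C
Reagents that add atoms: none
Why: Ley–Griffith oxidation of the primary alcohol under neutral conditions; the α-carbon is quaternary, so nothing can epimerise and the oxirane never meets acid.

Step 9
Reactants: 10 propargyl alcohol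
Product: 12 (2E)-3-iodo-2-methylprop-2-en-1-ol, via alkenylalane 11 (not isolated)
Conditions: Me3Al, Cp2ZrCl2 (25 mol %), CH2Cl2, 0 → 23 °C; then I2, THF, −30 → 0 °C
Reagents that add atoms: trimethylaluminium C[Al](C)C; iodine [I][I]
Why: Negishi zirconium-catalysed carboalumination (syn addition of methyl and aluminium, methyl to the internal carbon) followed by iodinolysis of the C–Al bond with retention, which fixes the E geometry.

Step 10
Reactants: 12 (2E)-3-iodo-2-methylprop-2-en-1-ol
Product: 13 (1E)-3-bromo-1-iodo-2-methylprop-1-ene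
Conditions: PBr3, Et2O, 0 °C
Reagents that add atoms: phosphorus tribromide BrP(Br)Br
Why: SN2 bromination of a primary allylic alcohol through its phosphite ester, with the alkenyl iodide untouched.

Step 11
Reactants: 13 (1E)-3-bromo-1-iodo-2-methylprop-1-ene
Product: 14 diethyl [(2E)-3-iodo-2-methylprop-2-en-1-yl]phosphonate
Conditions: P(OEt)3 (neat), 100 °C
Reagents that add atoms: triethyl phosphite CCOP(OCC)OCC
Why: Michaelis–Arbuzov reaction at the primary allylic bromide; an alkenyl iodide does not react with a phosphite without a metal catalyst.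

Step 12
Reactants: 9 (1S,4S,6R)-4-(tert-butyldimethylsilyloxy)-2,2,6-trimethyl-7-oxabicyclo[4.1.0]heptane-1-carbaldehyde, 14 diethyl [(2E)-3-iodo-2-methylprop-2-en-1-yl]phosphonate
Product: 15 (1S,4S,6R)-4-(tert-butyldimethylsilyloxy)-1-[(1E,3E)-4-iodo-3-methylbuta-1,3-dien-1-yl]-2,2,6-trimethyl-7-oxabicyclo[4.1.0]heptane
Conditions: 14, KN(SiMe3)2, THF, −78 °C; then 9, −78 → 0 °C
Reagents that add atoms: none
Why: Horner–Wadsworth–Emmons olefination with an allylic phosphonate anion; reversible addition to the hindered, non-enolisable aldehyde and syn-elimination of phosphate should favour the E C7=C8 alkene, the non-nucleophilic amide base leaves the C–I bond alone and the E iodoalkene comes unchanged from 14.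

Step 13
Reactants: 15 (1S,4S,6R)-4-(tert-butyldimethylsilyloxy)-1-[(1E,3E)-4-iodo-3-methylbuta-1,3-dien-1-yl]-2,2,6-trimethyl-7-oxabicyclo[4.1.0]heptane
Product: 16 (3S,5R,6S)-epoxy-ring C14 dienyl iodide with free 3-hydroxyl
Conditions: Bu4NF, THF, 0 → 23 °C
Reagents that add atoms: none
Why: Fluoride desilylation; the iodoalkene has no hydrogen on the neighbouring sp2 carbon and cannot eliminate, and the C3 alkoxide cannot reach the oxirane.

Step 14
Reactants: 16 (3S,5R,6S)-epoxy-ring C14 dienyl iodide with free 3-hydroxyl, 17 palmitoyl chloride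
Product: 18 (3S,5R,6S)-epoxy-ring C14 dienyl iodide palmitate
Conditions: pyridine, DMAP (cat.), CH2Cl2, 0 → 23 °C
Reagents that add atoms: none
Why: DMAP-catalysed acylation of the secondary alcohol under basic conditions that the acid-labile oxirane and the iodoalkene tolerate.

**ε-Ring fragment**

Step 15
Reactants: 19 α-ionone (racemic)
Product: 20 rac-3-oxo-α-ionone
Conditions: t-BuOOH, Rh2(cap)4 (1 mol %, cap = caprolactamate), K2CO3, CH2Cl2, 23 °C
Reagents that add atoms: tert-butyl hydroperoxide CC(C)(C)OO
Why: Radical allylic oxidation by tert-butylperoxyl radicals (dirhodium caprolactamate with the hydroperoxide); hydrogen is abstracted from the ring allylic CH2 at C3 and not from the hindered tertiary C6–H, and the mixed peroxide collapses to the enone.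

Step 16
Reactants: 20 rac-3-oxo-α-ionone
Product: 21 rac-3-oxo-α-ionone 9-ethylene ketal
Conditions: HOCH2CH2OH, HC(OMe)3, p-TsOH (cat.), 23 °C
Reagents that add atoms: ethylene glycol OCCO
Why: Acid-catalysed ketalisation with an orthoester as water scavenger; the unhindered side-chain methyl ketone should react in preference to the ring carbonyl, which is a β,β-disubstituted enone beside a neopentyl CH2.

Step 17
Reactants: 21 rac-3-oxo-α-ionone 9-ethylene ketal
Product: 23 rac-trans-3-hydroxy-α-ionone, via hydroxy ketal 22 (not isolated)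
Conditions: K[sBu3BH], THF, −78 °C; NaOH/H2O2 work-up; then 0.3 M HCl, acetone, 0 °C; chromatography
Reagents that add atoms: water O
Why: 1,2-Hydride reduction of the β,β-disubstituted ring enone followed by mild acetal hydrolysis; the bulky borohydride should attack C3 anti to the axial C1 methyl of the half-chair that holds the C6 side chain pseudoaxial, placing the hydroxyl trans to the side chain, and any cis isomer is removed by chromatography.

Step 18
Reactants: 23 rac-trans-3-hydroxy-α-ionone
Product: 24 (3R,6R)-3-hydroxy-α-ionone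
Conditions: lipase AK (Pseudomonas fluorescens), vinyl acetate, tert-butyl methyl ether, 23 °C, to about 55% conversion; chromatography
Reagents that add atoms: none
Why: Lipase-catalysed kinetic resolution by irreversible transesterification; on steric (Kazlauskas-type) grounds, with the gem-dimethyl flank as the large group, the enzyme should acylate the 3S alcohol and leave the (3R,6R) enantiomer, which is separated from the acetate.

Step 19
Reactants: 24 (3R,6R)-3-hydroxy-α-ionone
Product: 25 (3R,6R)-3-(tert-butyldimethylsilyloxy)-α-ionone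
Conditions: TBSCl, imidazole, DMF, 23 °C
Reagents that add atoms: tert-butyldimethylsilyl chloride CC(C)(C)[Si](C)(C)Cl
Why: Standard silylation of the allylic alcohol, masking it against the amide base and the organoaluminium reagent of the next two steps.

Step 20
Reactants: 25 (3R,6R)-3-(tert-butyldimethylsilyloxy)-α-ionone
Product: 27 (3R,6R)-TBS enyne, via dienyl phosphate 26 (not isolated)
Conditions: LiN(iPr)2 (1.1 equiv), THF, −78 °C; ClP(O)(OEt)2, −78 → 23 °C; then LiN(iPr)2 (2.3 equiv), −78 → 23 °C
Reagents that add atoms: none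
Why: Negishi alkyne synthesis from a methyl ketone (kinetic deprotonation at the methyl group, O-phosphorylation, then base-induced elimination of diethyl phosphate); the hindered doubly allylic C6–H is not expected to be removed at low temperature, so 6R is kept.

Step 21
Reactants: 27 (3R,6R)-TBS enyne
Product: 29 (3R,6R)-ε-ring C14 dienyl iodide TBS ether, via alkenylalane 28 (not isolated)
Conditions: Me3Al, Cp2ZrCl2 (30 mol %), ClCH2CH2Cl, 23 °C; then I2, THF, −30 → 0 °C
Reagents that add atoms: trimethylaluminium C[Al](C)C; iodine [I][I]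
Why: Negishi zirconium-catalysed methylalumination of the terminal alkyne of a conjugated enyne (syn, methyl to C9) and iodinolysis with retention give the E trisubstituted iodoalkene, while the trisubstituted ring alkene and the silyl ether do not react.

Step 22
Reactants: 29 (3R,6R)-ε-ring C14 dienyl iodide TBS ether
Product: 30 (3R,6R)-ε-ring C14 dienyl iodide with free 3-hydroxyl
Conditions: Bu4NF, THF, 0 → 23 °C
Reagents that add atoms: none
Why: Fluoride desilylation under non-acidic conditions that cannot ionise the allylic alcohol or eliminate the iodoalkene.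

Step 23
Reactants: 30 (3R,6R)-ε-ring C14 dienyl iodide with free 3-hydroxyl, 17 palmitoyl chloride
Product: 31 (3R,6R)-ε-ring C14 dienyl iodide palmitate
Conditions: pyridine, DMAP (cat.), CH2Cl2, 0 → 23 °C
Reagents that add atoms: none
Why: DMAP-catalysed acylation with retention at C3, since the C–O bond of the allylic alcohol is never broken.

**Pentaene linchpin**

Step 24
Reactants: 32 dibromomethane
Product: 33 tributyl(dibromomethyl)stannane
Conditions: LiN(iPr)2, THF/Et2O, −95 °C; then Bu3SnCl, −95 → 23 °C
Reagents that add atoms: tributyltin chloride CCCC[Sn](Cl)(CCCC)CCCC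
Why: Deprotonation of dibromomethane to its lithium carbenoid, which is stable only at very low temperature, and trapping at tin (carbenoid stannylation).

Step 25
Reactants: 34 (2E,4E,6E)-2,7-dimethylocta-2,4,6-trienedial
Product: 35 (2E,4E,6E,8E)-2,7-dimethyl-9-(4,4,5,5-tetramethyl-1,3,2-dioxaborolan-2-yl)nona-2,4,6,8-tetraenal
Conditions: 34 (3 equiv), Cl2CHBpin (1 equiv), CrCl2, LiI, THF, 23 °C, dark; excess 34 recovered
Reagents that add atoms: 2-(dichloromethyl)-4,4,5,5-tetramethyl-1,3,2-dioxaborolane ClC(Cl)B1OC(C)(C)C(C)(C)O1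
Why: Takai–Utimoto boryl olefination, in which a gem-dichromium species from the dihalomethylboronate adds to one aldehyde and anti-elimination gives the E alkenylboronate; the symmetric dialdehyde is used in excess so that mono-olefination dominates statistically.

Step 26
Reactants: 35 (2E,4E,6E,8E)-2,7-dimethyl-9-(4,4,5,5-tetramethyl-1,3,2-dioxaborolan-2-yl)nona-2,4,6,8-tetraenal, 33 tributyl(dibromomethyl)stannane
Product: 36 tributyl[(1E,3E,5E,7E,9E)-3,8-dimethyl-10-(4,4,5,5-tetramethyl-1,3,2-dioxaborolan-2-yl)deca-1,3,5,7,9-pentaen-1-yl]stannane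
Conditions: CrCl2, LiI, THF/DMF, 23 °C, dark; chromatography on Et3N-deactivated neutral alumina
Reagents that add atoms: none
Why: Hodgson variant of the Takai olefination, in which the gem-dichromium reagent from 33 turns the remaining aldehyde into the E alkenylstannane; the pinacol boronate and the polyene are inert to divalent chromium.

**Three-component coupling**

Step 27
Reactants: 18 (3S,5R,6S)-epoxy-ring C14 dienyl iodide palmitate, 36 tributyl[(1E,3E,5E,7E,9E)-3,8-dimethyl-10-(4,4,5,5-tetramethyl-1,3,2-dioxaborolan-2-yl)deca-1,3,5,7,9-pentaen-1-yl]stannane, 31 (3R,6R)-ε-ring C14 dienyl iodide palmitate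
Product: 38 lutein 5,6-epoxide dipalmitate (target), via heptaenyl boronate 37 (not isolated)
Conditions: 18 (1.0 equiv), 36 (1.0 equiv, freshly purified), Pd2(dba)3 (2.5 mol %), AsPh3 (20 mol %), THF/DMF, 23 °C, argon, dark; then 31 (1.05 equiv), PdCl2(dppf) (5 mol %), degassed aq. K3PO4 (3 M), 23 → 40 °C; chromatography on Et3N-deactivated silica, crystallisation away from light and acid
Reagents that add atoms: none
Why: Zerovalent palladium inserts into the C10–I bond of 18 with retention, the tributylstannyl terminus (C11) of 36 transmetallates under neutral conditions (accelerated by AsPh3) and reductive elimination forms C10–C11, the pinacol boronate at C11′ remaining inert because neither base nor fluoride is present. After phosphate is added, the boronate transmetallates (through its hydroxo "ate" form or a palladium hydroxide) to the alkenylpalladium iodide formed from 31, and reductive elimination forms C10′–C11′. The closest known reaction type is the one-pot Stille–Suzuki sequence on 1-boryl-2-stannylalkene linchpins, together with the bidirectional Stille or Suzuki assembly of carotenoid polyenes from bis-metallated cores. No ring is closed and no stereocentre is created; all nine chain double bonds keep the E geometry built into the three pieces because every elementary step is stereoretentive. The step needs tin-before-boron chemoselectivity, secured by withholding base until 18 is consumed and by exact 1:1 stoichiometry, and it needs C–I oxidative addition to outrun ionisation of the allylic C6–O oxirane bond and of the allylic C3′ palmitate, which fast room-temperature insertion into alkenyl iodides, the steric shielding of both allylic C–O bonds and the late addition of 31 with a chelating phosphine should provide. The neutral to mildly basic medium spares both esters and prevents rearrangement of the 5,6-oxirane to the 5,8-furanoid.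

**Compound list**

1 | ketoisophorone (2,6,6-trimethylcyclohex-2-ene-1,4-dione) | CC1=CC(=O)CC(C)(C)C1=O | starting material
2 | (6R)-levodione ((6R)-2,2,6-trimethylcyclohexane-1,4-dione) | O=C1CC(C)(C)C(=O)[C@H](C)C1 | intermediate
3 | (4R,6R)-actinol ((4R,6R)-4-hydroxy-2,2,6-trimethylcyclohexanone, hydroxyl trans to the C6 methyl) | O[C@H]1CC(C)(C)C(=O)[C@H](C)C1 | intermediate
4 | (4R,6R)-4-(tert-butyldimethylsilyloxy)-2,2,6-trimethylcyclohexanone | CC(C)(C)[Si](C)(C)O[C@H]1CC(C)(C)C(=O)[C@H](C)C1 | intermediate
5 | (4R)-4-(tert-butyldimethylsilyloxy)-2,6,6-trimethylcyclohex-1-en-1-yl trifluoromethanesulfonate | CC(C)(C)[Si](C)(C)O[C@H]1CC(C)(C)C(OS(=O)(=O)C(F)(F)F)=C(C)C1 | intermediate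
6 | methyl (4R)-4-(tert-butyldimethylsilyloxy)-2,6,6-trimethylcyclohex-1-ene-1-carboxylate | CC(C)(C)[Si](C)(C)O[C@H]1CC(C)(C)C(C(=O)OC)=C(C)C1 | intermediate
7 | [(4R)-4-(tert-butyldimethylsilyloxy)-2,6,6-trimethylcyclohex-1-en-1-yl]methanol | CC(C)(C)[Si](C)(C)O[C@H]1CC(C)(C)C(CO)=C(C)C1 | intermediate
8 | [(1R,4S,6R)-4-(tert-butyldimethylsilyloxy)-2,2,6-trimethyl-7-oxabicyclo[4.1.0]heptan-1-yl]methanol (oxirane anti to the silyloxy group) | CC(C)(C)[Si](C)(C)O[C@H]1CC(C)(C)[C@]2(CO)O[C@]2(C)C1 | intermediate
9 | (1S,4S,6R)-4-(tert-butyldimethylsilyloxy)-2,2,6-trimethyl-7-oxabicyclo[4.1.0]heptane-1-carbaldehyde | CC(C)(C)[Si](C)(C)O[C@H]1CC(C)(C)[C@]2(C=O)O[C@]2(C)C1 | intermediate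
10 | propargyl alcohol (prop-2-yn-1-ol) | C#CCO | starting material
11 | alkenylalane from 10: (E)-Me2Al–CH=C(CH3)–CH2–O–AlMe2 | C[Al](C)OC/C(C)=C/[Al](C)C | intermediate (not isolated)
12 | (2E)-3-iodo-2-methylprop-2-en-1-ol | OC/C(C)=C/I | intermediate
13 | (1E)-3-bromo-1-iodo-2-methylprop-1-ene | BrC/C(C)=C/I | intermediate
14 | diethyl [(2E)-3-iodo-2-methylprop-2-en-1-yl]phosphonate | CCOP(=O)(OCC)C/C(C)=C/I | intermediate
15 | (1S,4S,6R)-4-(tert-butyldimethylsilyloxy)-1-[(1E,3E)-4-iodo-3-methylbuta-1,3-dien-1-yl]-2,2,6-trimethyl-7-oxabicyclo[4.1.0]heptane (carotenoid numbering 3S,5R,6S) | CC(C)(C)[Si](C)(C)O[C@H]1CC(C)(C)[C@]2(/C=C/C(C)=C/I)O[C@]2(C)C1 | intermediate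
16 | (3S,5R,6S)-epoxy-ring C14 dienyl iodide with free 3-hydroxyl (15 without the silyl group) | O[C@H]1CC(C)(C)[C@]2(/C=C/C(C)=C/I)O[C@]2(C)C1 | intermediate
17 | palmitoyl chloride (hexadecanoyl chloride) | CCCCCCCCCCCCCCCC(=O)Cl | starting material
18 | (3S,5R,6S)-epoxy-ring C14 dienyl iodide palmitate (16 acylated at O3; 7E,9E) | CCCCCCCCCCCCCCCC(=O)O[C@H]1CC(C)(C)[C@]2(/C=C/C(C)=C/I)O[C@]2(C)C1 | intermediate
19 | α-ionone (racemic) | CC1=CCCC(C)(C)C1/C=C/C(C)=O | starting material
20 | rac-3-oxo-α-ionone ((3E)-4-(2,6,6-trimethyl-4-oxocyclohex-2-en-1-yl)but-3-en-2-one) | CC1=CC(=O)CC(C)(C)C1/C=C/C(C)=O | intermediate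
21 | rac-3-oxo-α-ionone 9-ethylene ketal (dioxolane at the side-chain ketone) | CC1=CC(=O)CC(C)(C)C1/C=C/C1(C)OCCO1 | intermediate
22 | rac-trans-3-hydroxy-α-ionone 9-ethylene ketal (racemate, both enantiomers written) | CC1(/C=C/[C@H]2C(C)=C[C@H](O)CC2(C)C)OCCO1.CC1(/C=C/[C@@H]2C(C)=C[C@@H](O)CC2(C)C)OCCO1 | intermediate (not isolated)
23 | rac-trans-3-hydroxy-α-ionone (racemate of 3R,6R and 3S,6S, both written) | CC(=O)/C=C/[C@H]1C(C)=C[C@H](O)CC1(C)C.CC(=O)/C=C/[C@@H]1C(C)=C[C@@H](O)CC1(C)C | intermediate
24 | (3R,6R)-3-hydroxy-α-ionone ((3E)-4-[(1R,4R)-4-hydroxy-2,6,6-trimethylcyclohex-2-en-1-yl]but-3-en-2-one) | CC(=O)/C=C/[C@H]1C(C)=C[C@H](O)CC1(C)C | intermediate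
25 | (3R,6R)-3-(tert-butyldimethylsilyloxy)-α-ionone | CC(=O)/C=C/[C@H]1C(C)=C[C@H](O[Si](C)(C)C(C)(C)C)CC1(C)C | intermediate
26 | dienyl diethyl phosphate of 25 (enol phosphate at C9, terminal CH2) | C=C(OP(=O)(OCC)OCC)/C=C/[C@H]1C(C)=C[C@H](O[Si](C)(C)C(C)(C)C)CC1(C)C | intermediate (not isolated)
27 | (3R,6R)-TBS enyne (ring C6 bearing the (1E)-but-1-en-3-ynyl chain; 3-OTBS) | C#C/C=C/[C@H]1C(C)=C[C@H](O[Si](C)(C)C(C)(C)C)CC1(C)C | intermediate
28 | alkenylalane from 27 ((E)-dimethylalumanyl at C10, methyl at C9) | C[Al](C)/C=C(C)/C=C/[C@H]1C(C)=C[C@H](O[Si](C)(C)C(C)(C)C)CC1(C)C | intermediate (not isolated)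
29 | (3R,6R)-ε-ring C14 dienyl iodide TBS ether ((1E,3E)-4-iodo-3-methylbuta-1,3-dienyl at C6; 3-OTBS) | I/C=C(C)/C=C/[C@H]1C(C)=C[C@H](O[Si](C)(C)C(C)(C)C)CC1(C)C | intermediate
30 | (3R,6R)-ε-ring C14 dienyl iodide with free 3-hydroxyl | I/C=C(C)/C=C/[C@H]1C(C)=C[C@H](O)CC1(C)C | intermediate
31 | (3R,6R)-ε-ring C14 dienyl iodide palmitate ((1R,4R)-4-[(1E,3E)-4-iodo-3-methylbuta-1,3-dien-1-yl]-3,5,5-trimethylcyclohex-2-en-1-yl hexadecanoate) | I/C=C(C)/C=C/[C@H]1C(C)=C[C@H](OC(=O)CCCCCCCCCCCCCCC)CC1(C)C | intermediate
32 | dibromomethane | BrCBr | starting material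
33 | tributyl(dibromomethyl)stannane | CCCC[Sn](CCCC)(CCCC)C(Br)Br | intermediate
34 | (2E,4E,6E)-2,7-dimethylocta-2,4,6-trienedial | O=C/C(C)=C/C=C/C=C(C)/C=O | starting material
35 | (2E,4E,6E,8E)-2,7-dimethyl-9-(4,4,5,5-tetramethyl-1,3,2-dioxaborolan-2-yl)nona-2,4,6,8-tetraenal | O=C/C(C)=C/C=C/C=C(C)/C=C/B1OC(C)(C)C(C)(C)O1 | intermediate
36 | C12 pentaene tin/boron linchpin: tributyl[(1E,3E,5E,7E,9E)-3,8-dimethyl-10-(4,4,5,5-tetramethyl-1,3,2-dioxaborolan-2-yl)deca-1,3,5,7,9-pentaen-1-yl]stannane | CCCC[Sn](CCCC)(CCCC)/C=C/C(C)=C/C=C/C=C(C)/C=C/B1OC(C)(C)C(C)(C)O1 | intermediate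
37 | heptaenyl pinacol boronate: the (3S,5R,6S)-epoxy ring palmitate carrying the all-E C7–C11′ heptaene, boron at C11′ | CCCCCCCCCCCCCCCC(=O)O[C@H]1CC(C)(C)[C@]2(/C=C/C(C)=C/C=C/C(C)=C/C=C/C=C(C)/C=C/B3OC(C)(C)C(C)(C)O3)O[C@]2(C)C1 | intermediate (not isolated)
38 | lutein 5,6-epoxide dipalmitate, all-E (3S,5R,6S,3′R,6′R)-5,6-epoxy-5,6-dihydro-β,ε-carotene-3,3′-diyl dihexadecanoate | CCCCCCCCCCCCCCCC(=O)O[C@H]1CC(C)(C)[C@]2(/C=C/C(C)=C/C=C/C(C)=C/C=C/C=C(C)/C=C/C=C(C)/C=C/[C@H]3C(C)=C[C@H](OC(=O)CCCCCCCCCCCCCCC)CC3(C)C)O[C@]2(C)C1 | target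

**Step count and risks**

Total step count: 27. Longest linear sequence: 12 steps (steps 1–8, 12–14 and 27, from ketoisophorone).

Steps most likely to fail:

Step 27. The order tin-before-boron may be lost through premature activation or homocoupling of the boronate. Zerovalent palladium may also ionise the allylic C3′ ester or the allylic oxirane bond, and the long polyene may degrade during the aqueous base phase. The fallback takes the allylic ester out of the palladium chemistry and splits the operation. It sets out from 18 and 36, which are coupled alone under the same Stille conditions, and heptaenyl boronate 37 is then isolated on deactivated alumina. 37 is coupled in a second flask with the free allylic alcohol 30 (Pd(OAc)2, SPhos, K3PO4, THF/water, 23 °C) to give lutein 5,6-epoxide 3-palmitate F1. The 3′-hydroxyl is acylated last with 17 (pyridine, DMAP, CH2Cl2, 0 °C), which returns to the route at 38.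

Step 12. The γ-iodo allylic phosphonate anion may decompose by loss of iodide before it meets the hindered aldehyde, or geometric control at C7=C8 may be poor. The fallback carries tin instead of iodine through the olefination. It sets out from 14, which is stannylated with Bu3SnSnBu3 and Pd(PPh3)4 to give diethyl [(2E)-2-methyl-3-(tributylstannyl)prop-2-en-1-yl]phosphonate F2. Horner–Wadsworth–Emmons reaction of F2 (KN(SiMe3)2, THF, −78 °C) with 9 gives the TBS epoxy dienylstannane F3. Iododestannylation with retention (I2, NaHCO3, CH2Cl2, 0 °C) returns to the route at 15.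

Step 18. The lipase may discriminate poorly between the enantiomers, or in the opposite sense, so that the recovered alcohol is of low enantiomeric purity. The fallback resolves through covalent diastereomers and does not depend on the enzyme. It sets out from 23, which is acylated with (1S)-camphanic chloride (pyridine, DMAP, CH2Cl2) to give (3R,6R)-3-hydroxy-α-ionone (1S)-camphanate F4 and (3S,6S)-3-hydroxy-α-ionone (1S)-camphanate F5. These are separated by chromatography and crystallisation, and saponification of F4 (LiOH, THF/water, 0 °C) returns to the route at 24.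

Further compounds
F1 | step 27 | lutein 5,6-epoxide 3-palmitate (3′-hydroxyl free) | CCCCCCCCCCCCCCCC(=O)O[C@H]1CC(C)(C)[C@]2(/C=C/C(C)=C/C=C/C(C)=C/C=C/C=C(C)/C=C/C=C(C)/C=C/[C@H]3C(C)=C[C@H](O)CC3(C)C)O[C@]2(C)C1
F2 | step 12 | diethyl [(2E)-2-methyl-3-(tributylstannyl)prop-2-en-1-yl]phosphonate | CCCC[Sn](CCCC)(CCCC)/C=C(C)/CP(=O)(OCC)OCC
F3 | step 12 | TBS epoxy dienylstannane (15 with tributylstannyl in place of iodine) | CC(C)(C)[Si](C)(C)O[C@H]1CC(C)(C)[C@]2(/C=C/C(C)=C/[Sn](CCCC)(CCCC)CCCC)O[C@]2(C)C1
F4 | step 18 | (3R,6R)-3-hydroxy-α-ionone (1S)-camphanate | CC(=O)/C=C/[C@H]1C(C)=C[C@H](OC(=O)[C@@]23CC[C@@](C)(C(=O)O2)C3(C)C)CC1(C)C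
F5 | step 18 | (3S,6S)-3-hydroxy-α-ionone (1S)-camphanate | CC(=O)/C=C/[C@@H]1C(C)=C[C@@H](OC(=O)[C@@]23CC[C@@](C)(C(=O)O2)C3(C)C)CC1(C)C
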